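**Plan**

Numbering (daucane): ring A = C1 (quaternary, CH3)–C2–C3–C4 (OH, isopropyl)–C5 (H); ring B = C1–C5–C6 (O-aroyl)–C7–C8 (CH3)=C9–C10 (O-angeloyl).
1. Retrosynthetic cuts, in order: the two ester C–O bonds; C8=C9 (ring B, ring-closing metathesis); C6–C7 and C9–C10 (2-methylallyl and vinyl additions to aldehydes); C4–C5 together with a temporary O4–C6 lactone bond; C1–C10 (conjugate addition).
2. Enabling feature: ring A with C6 on C5, between C4(OH)(iPr) and C1(CH3), is a ring-contracted p-menthane. With C6 put back between C4 and C5 it is the 1-methyl-4-isopropylcyclohexane ring of terpinen-4-ol, carbinol C4 included. C4–C5 is therefore made by a 1,2-shift of C4 from C6 to C5 (Wolff ring contraction), which cleaves the C4–C6 bond of the terpene ring and keeps its stereocentre.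
3. Forward order: six-membered terpene ring (oxidised at C6, C1 made quaternary) → ring A plus a temporary β-lactone (key step) → C10 and C6 carbinols → ring B by metathesis → esters.
4. Stereochemistry: C4 from (S)-terpinen-4-ol (retained in the shift); C1 by axial cuprate addition anti to the axial silyloxy group; C5 by the obligatory cis fusion of the β-lactone; C6 by chelation-controlled Grignard addition; C10 by catalyst-controlled vinyl transfer; the Z-enoate from angelic acid.

Key step: step 5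

Assumption: (S)-(+)-terpinen-4-ol (1) is taken as enantiomerically pure commercial material; it supplies C4 and, through it, every other stereocentre except C10.

**Route**

Step 1
Reactants: 1 (S)-terpinen-4-ol [(1S)-4-methyl-1-(propan-2-yl)cyclohex-3-en-1-ol]
Product: 2 (6R)-6-hydroxy-3-methyl-6-(propan-2-yl)cyclohex-2-en-1-one
Conditions: t-BuOOH (5 equiv), Rh2(cap)4 (cap = caprolactamate; 1 mol%), K2CO3 (0.5 equiv), CH2Cl2, rt
Reagents that add atoms: tert-butyl hydroperoxide, CC(C)(C)OO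
Why: Radical allylic oxidation should occur at the ring CH2 next to the CH end of the trisubstituted alkene, as in 1-methylcyclohexenes and at C-7 of Δ5-steroids, to give the β-methyl enone without touching the carbinol stereocentre.

Step 2
Reactants: 2 (6R)-6-hydroxy-3-methyl-6-(propan-2-yl)cyclohex-2-en-1-one
Product: 3 (6R)-3-methyl-6-(propan-2-yl)-6-[(triethylsilyl)oxy]cyclohex-2-en-1-one
Conditions: Et3SiOTf, 2,6-lutidine, CH2Cl2, −78 to 0 °C
Reagents that add atoms: triethylsilyl trifluoromethanesulfonate, CC[Si](CC)(CC)OS(=O)(=O)C(F)(F)F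
Why: O-Silylation of the hindered tertiary alcohol with a silyl triflate gives a non-chelating ether that prefers the axial position next to the carbonyl, which step 3 needs; no stereocentre is formed.

Step 3
Reactants: 3 (6R)-3-methyl-6-(propan-2-yl)-6-[(triethylsilyl)oxy]cyclohex-2-en-1-one
Product: 5 (2R,5S)-5-ethenyl-5-methyl-2-(propan-2-yl)-2-[(triethylsilyl)oxy]cyclohexan-1-one, via trimethylsilyl enol ether 4 (not isolated)
Conditions: CH2=CHMgBr (2 equiv), CuBr·SMe2 (10 mol%), Me3SiCl (2.5 equiv), THF, −78 to −40 °C; then K2CO3 (cat.), MeOH, 0 °C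
Reagents that add atoms: vinylmagnesium bromide, C=C[Mg]Br
Why: Copper-catalysed conjugate addition of a vinyl Grignard reagent, accelerated by Me3SiCl, should create the quaternary C1 by axial attack on the half-chair with isopropyl equatorial and silyloxy axial at C4, so that vinyl enters anti to that oxygen and the C1 methyl ends cis to it.

Step 4
Reactants: 5 (2R,5S)-5-ethenyl-5-methyl-2-(propan-2-yl)-2-[(triethylsilyl)oxy]cyclohexan-1-one
Product: 8 (3R,6R)-2-diazo-3-ethenyl-6-hydroxy-3-methyl-6-(propan-2-yl)cyclohexan-1-one, via trifluoroacetyl ketone 6 (not isolated), via silyl diazoketone 7 (not isolated)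
Conditions: LiN(SiMe3)2, THF, −78 °C; CF3CO2CH2CF3; then MeSO2N3, Et3N, H2O, MeCN, rt; then Bu4NF, THF, 0 °C
Reagents that add atoms: methanesulfonyl azide, CS(=O)(=O)N=[N+]=[N-]
Why: Detrifluoroacetylative diazo transfer (Regitz type) at C5, the only enolisable position, followed by fluoride desilylation, should give the free hydroxy diazoketone; no stereocentre is formed or touched.

Step 5
Reactants: 8 (3R,6R)-2-diazo-3-ethenyl-6-hydroxy-3-methyl-6-(propan-2-yl)cyclohexan-1-one
Product: 10 (1R,2R,5R)-2-ethenyl-2-methyl-5-(propan-2-yl)-6-oxabicyclo[3.2.0]heptan-7-one, via hydroxy ketene 9 (not isolated)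
Conditions: hν (medium-pressure Hg lamp, Pyrex, λ > 300 nm), THF (0.005 M), i-Pr2NEt (10 mol%), 0 °C to rt
Reagents that add atoms: none
Why: Proposed new method: irradiation expels N2 from the s-Z-locked diazoketone with concerted 1,2-shift of C4 (the ring carbon that carries OH and isopropyl) from the carbonyl carbon C6 to the diazo carbon C5 (Wolff rearrangement), which makes the C4–C5 bond, contracts the six-membered terpene ring to ring A and leaves C6 as the carbon of an exocyclic ketene 9, to which the tertiary hydroxyl on C4 then adds. The closest known reaction types are the Wolff ring contraction of 2-diazocycloalkanones with capture of the ketene by an external alcohol and the closure of β-lactones from β-hydroxy acyl derivatives (thiol ester aldolates, sulfonyl-activated β-hydroxy acids); new is only the capture of a Wolff ketene by its own β-hydroxyl. Ring A is closed by a 1,2-alkyl shift to the carbene carbon (ring contraction with retention at the migrating C4), the four-membered lactone by 4-exo-dig attack of O4 on the ketene carbon C6. The one new stereocentre, C5, is controlled by the lactone itself: a four-membered ring fused to a five-membered ring can only be cis-fused, so C6 must end on the face of the C4 oxygen and H-5 on the face of the isopropyl group, whichever way the proton is delivered. The step needs the Wolff shift to win over other carbene paths and intramolecular ketene capture to win over intermolecular capture: C1 is quaternary (no 1,2-hydride shift), the cyclic s-Z geometry and direct irradiation favour the concerted shift over O–H insertion, and high dilution in an aprotic solvent with a catalytic amine as proton shuttle leaves the neighbouring hydroxyl as the only nucleophile.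

Step 6
Reactants: 10 (1R,2R,5R)-2-ethenyl-2-methyl-5-(propan-2-yl)-6-oxabicyclo[3.2.0]heptan-7-one
Product: 12 (1R,2S,5R)-2-methyl-7-oxo-5-(propan-2-yl)-6-oxabicyclo[3.2.0]heptane-2-carbaldehyde, via ozonide 11 (not isolated)
Conditions: O3, CH2Cl2, −78 °C; then PPh3, −78 °C to rt
Reagents that add atoms: ozone, [O-][O+]=O
Why: Ozonolysis with reductive work-up should convert the vinyl group into the C10 aldehyde, which cannot enolise; the lactone and all stereocentres are inert.

Step 7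
Reactants: 12 (1R,2S,5R)-2-methyl-7-oxo-5-(propan-2-yl)-6-oxabicyclo[3.2.0]heptane-2-carbaldehyde
Product: 13 (1R,2S,5R)-2-[(1R)-1-hydroxyprop-2-en-1-yl]-2-methyl-5-(propan-2-yl)-6-oxabicyclo[3.2.0]heptan-7-one
Conditions: (CH2=CH)2Zn (2 equiv; from CH2=CHMgBr and ZnCl2, Et2O/dioxane, Mg salts filtered off), (+)-MIB [(2R)-3-exo-morpholinoisoborneol, 10 mol%], toluene, 0 °C
Reagents that add atoms: divinylzinc, C=C[Zn]C=C (made in the flask from vinylmagnesium bromide, C=C[Mg]Br, and ZnCl2)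
Why: Amino-alcohol-catalysed asymmetric addition of an alkenylzinc reagent to an aldehyde should, with the (+)-ligand, deliver vinyl to the Re face of the neopentyl-type aldehyde and set C10 as R under catalyst control.

Step 8
Reactants: 13 (1R,2S,5R)-2-[(1R)-1-hydroxyprop-2-en-1-yl]-2-methyl-5-(propan-2-yl)-6-oxabicyclo[3.2.0]heptan-7-one
Product: 14 (1R,2S,5R)-2-methyl-5-(propan-2-yl)-2-{(1R)-1-[(triethylsilyl)oxy]prop-2-en-1-yl}-6-oxabicyclo[3.2.0]heptan-7-one
Conditions: Et3SiOTf, 2,6-lutidine, CH2Cl2, −78 °C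
Reagents that add atoms: triethylsilyl trifluoromethanesulfonate, CC[Si](CC)(CC)OS(=O)(=O)C(F)(F)F
Why: Silyl ether protection keeps the C10 carbinol apart from the C6 carbinol made later, so that the two can be esterified differently; no stereocentre is formed.

Step 9
Reactants: 14 (1R,2S,5R)-2-methyl-5-(propan-2-yl)-2-{(1R)-1-[(triethylsilyl)oxy]prop-2-en-1-yl}-6-oxabicyclo[3.2.0]heptan-7-one
Product: 15 (1R,2S,3S)-2-(hydroxymethyl)-3-methyl-1-(propan-2-yl)-3-{(1R)-1-[(triethylsilyl)oxy]prop-2-en-1-yl}cyclopentan-1-ol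
Conditions: LiAlH4, THF, 0 °C
Reagents that add atoms: none
Why: Hydride reduction of the strained β-lactone with acyl–oxygen cleavage should give the 1,3-diol, freeing the C4 hydroxyl and leaving C6 as a primary alcohol; no stereocentre is touched.

Step 10
Reactants: 15 (1R,2S,3S)-2-(hydroxymethyl)-3-methyl-1-(propan-2-yl)-3-{(1R)-1-[(triethylsilyl)oxy]prop-2-en-1-yl}cyclopentan-1-ol
Product: 16 (1R,2S,5R)-5-hydroxy-2-methyl-5-(propan-2-yl)-2-{(1R)-1-[(triethylsilyl)oxy]prop-2-en-1-yl}cyclopentane-1-carbaldehyde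
Conditions: Dess–Martin periodinane, pyridine, CH2Cl2, 0 °C
Reagents that add atoms: none
Why: Periodinane oxidation takes the primary alcohol to the aldehyde while the tertiary C4 alcohol cannot react; the β-hydroxy aldehyde is used at once to avoid retro-aldol cleavage or dehydration.

Step 11
Reactants: 16 (1R,2S,5R)-5-hydroxy-2-methyl-5-(propan-2-yl)-2-{(1R)-1-[(triethylsilyl)oxy]prop-2-en-1-yl}cyclopentane-1-carbaldehyde
Product: 17 (1R,2S,3S)-2-[(1S)-1-hydroxy-3-methylbut-3-en-1-yl]-3-methyl-1-(propan-2-yl)-3-{(1R)-1-[(triethylsilyl)oxy]prop-2-en-1-yl}cyclopentan-1-ol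
Conditions: CH2=C(CH3)CH2MgCl (3 equiv), Et2O/CH2Cl2, −78 °C
Reagents that add atoms: 2-methylallylmagnesium chloride, CC(=C)C[Mg]Cl
Why: Chelation-controlled Grignard addition (Cram chelate model): the first equivalent forms the C4 magnesium alkoxide, which binds the aldehyde oxygen in a six-membered chelate cis-fused to ring A, and the second adds to the aldehyde face next to H-5 and away from the quaternary C1, which should set C6 as S.

Step 12
Reactants: 17 (1R,2S,3S)-2-[(1S)-1-hydroxy-3-methylbut-3-en-1-yl]-3-methyl-1-(propan-2-yl)-3-{(1R)-1-[(triethylsilyl)oxy]prop-2-en-1-yl}cyclopentan-1-ol; 18 4-[(tert-butyldimethylsilyl)oxy]benzoic acid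
Product: 20 (1S)-1-[(1S,2R,5S)-2-hydroxy-5-methyl-2-(propan-2-yl)-5-{(1R)-1-[(triethylsilyl)oxy]prop-2-en-1-yl}cyclopentyl]-3-methylbut-3-en-1-yl 4-[(tert-butyldimethylsilyl)oxy]benzoate, via O-acylisourea 19 (not isolated)
Conditions: DCC, DMAP (cat.), CH2Cl2, rt
Reagents that add atoms: none
Why: Steglich esterification should acylate the secondary C6 hydroxyl while the tertiary C4 hydroxyl stays free; no stereocentre is touched.

Step 13
Reactants: 20 (1S)-1-[(1S,2R,5S)-2-hydroxy-5-methyl-2-(propan-2-yl)-5-{(1R)-1-[(triethylsilyl)oxy]prop-2-en-1-yl}cyclopentyl]-3-methylbut-3-en-1-yl 4-[(tert-butyldimethylsilyl)oxy]benzoate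
Product: 21 (3R,3aS,4S,8R,8aS)-3-hydroxy-6,8a-dimethyl-3-(propan-2-yl)-8-[(triethylsilyl)oxy]-1,2,3,3a,4,5,8,8a-octahydroazulen-4-yl 4-[(tert-butyldimethylsilyl)oxy]benzoate
Conditions: second-generation Grubbs catalyst (H2IMes)(PCy3)Cl2Ru=CHPh (10 mol%), toluene, 80 °C
Reagents that add atoms: none
Why: Ring-closing metathesis between the vinyl group on C10 and the 1,1-disubstituted alkene at C8 should close ring B as the trisubstituted C8=C9 cycloheptene on the trans-disposed side chains of ring A; no stereocentre is formed.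

Step 14
Reactants: 21 (3R,3aS,4S,8R,8aS)-3-hydroxy-6,8a-dimethyl-3-(propan-2-yl)-8-[(triethylsilyl)oxy]-1,2,3,3a,4,5,8,8a-octahydroazulen-4-yl 4-[(tert-butyldimethylsilyl)oxy]benzoate
Product: 22 (3R,3aS,4S,8R,8aS)-3,8-dihydroxy-6,8a-dimethyl-3-(propan-2-yl)-1,2,3,3a,4,5,8,8a-octahydroazulen-4-yl 4-[(tert-butyldimethylsilyl)oxy]benzoate
Conditions: HF·pyridine, pyridine, THF, 0 °C
Reagents that add atoms: none
Why: Acidic fluoride should cleave the alkyl triethylsilyl ether at C10 faster than the aryl tert-butyldimethylsilyl ether, releasing the C10 alcohol selectively.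

Step 15
Reactants: 22 (3R,3aS,4S,8R,8aS)-3,8-dihydroxy-6,8a-dimethyl-3-(propan-2-yl)-1,2,3,3a,4,5,8,8a-octahydroazulen-4-yl 4-[(tert-butyldimethylsilyl)oxy]benzoate; 23 angelic acid [(2Z)-2-methylbut-2-enoic acid]
Product: 25 (3R,3aS,4S,8R,8aS)-3-hydroxy-6,8a-dimethyl-8-{[(2Z)-2-methylbut-2-enoyl]oxy}-3-(propan-2-yl)-1,2,3,3a,4,5,8,8a-octahydroazulen-4-yl 4-[(tert-butyldimethylsilyl)oxy]benzoate, via mixed anhydride 24 (not isolated)
Conditions: 23, 2,4,6-Cl3C6H2COCl, Et3N, toluene, rt; then 22, toluene, 80 °C (no DMAP)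
Reagents that add atoms: none
Why: Yamaguchi esterification through the mixed anhydride, run without a nucleophilic catalyst, should acylate the secondary allylic C10 hydroxyl (not the tertiary C4 hydroxyl) with retention at C10 and without Z-to-E isomerisation of the enoate.

Step 16
Reactants: 25 (3R,3aS,4S,8R,8aS)-3-hydroxy-6,8a-dimethyl-8-{[(2Z)-2-methylbut-2-enoyl]oxy}-3-(propan-2-yl)-1,2,3,3a,4,5,8,8a-octahydroazulen-4-yl 4-[(tert-butyldimethylsilyl)oxy]benzoate
Product: 26 (3R,3aS,4S,8R,8aS)-3-hydroxy-6,8a-dimethyl-8-{[(2Z)-2-methylbut-2-enoyl]oxy}-3-(propan-2-yl)-1,2,3,3a,4,5,8,8a-octahydroazulen-4-yl 4-hydroxybenzoate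
Conditions: Bu4NF, AcOH, THF, 0 °C
Reagents that add atoms: none
Why: Buffered fluoride cleaves the aryl silyl ether to the phenol without touching the two esters or any stereocentre.

**Compound list**

1 | (S)-terpinen-4-ol, (1S)-4-methyl-1-(propan-2-yl)cyclohex-3-en-1-ol | CC1=CC[C@](O)(C(C)C)CC1 | starting material
2 | (6R)-6-hydroxy-3-methyl-6-(propan-2-yl)cyclohex-2-en-1-one | CC1=CC(=O)[C@](O)(C(C)C)CC1 | intermediate
3 | (6R)-3-methyl-6-(propan-2-yl)-6-[(triethylsilyl)oxy]cyclohex-2-en-1-one | CC1=CC(=O)[C@](O[Si](CC)(CC)CC)(C(C)C)CC1 | intermediate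
4 | triethyl{[(1R,4R)-4-ethenyl-4-methyl-1-(propan-2-yl)-2-[(trimethylsilyl)oxy]cyclohex-2-en-1-yl]oxy}silane (not isolated) | C=C[C@]1(C)C=C(O[Si](C)(C)C)[C@](O[Si](CC)(CC)CC)(C(C)C)CC1 | intermediate
5 | (2R,5S)-5-ethenyl-5-methyl-2-(propan-2-yl)-2-[(triethylsilyl)oxy]cyclohexan-1-one | C=C[C@]1(C)CC(=O)[C@](O[Si](CC)(CC)CC)(C(C)C)CC1 | intermediate
6 | (3R,6R)-3-ethenyl-3-methyl-6-(propan-2-yl)-6-[(triethylsilyl)oxy]-2-(trifluoroacetyl)cyclohexan-1-one (C-2 epimers and enol form; not isolated) | C=C[C@]1(C)C(C(=O)C(F)(F)F)C(=O)[C@](O[Si](CC)(CC)CC)(C(C)C)CC1 | intermediate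
7 | (3R,6R)-2-diazo-3-ethenyl-3-methyl-6-(propan-2-yl)-6-[(triethylsilyl)oxy]cyclohexan-1-one (not isolated) | C=C[C@]1(C)C(=[N+]=[N-])C(=O)[C@](O[Si](CC)(CC)CC)(C(C)C)CC1 | intermediate
8 | (3R,6R)-2-diazo-3-ethenyl-6-hydroxy-3-methyl-6-(propan-2-yl)cyclohexan-1-one | C=C[C@]1(C)C(=[N+]=[N-])C(=O)[C@](O)(C(C)C)CC1 | intermediate
9 | [(2R,5R)-2-ethenyl-5-hydroxy-2-methyl-5-(propan-2-yl)cyclopentylidene]methanone (hydroxy ketene; not isolated) | C=C[C@@]1(C)CC[C@@](O)(C(C)C)C1=C=O | intermediate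
10 | (1R,2R,5R)-2-ethenyl-2-methyl-5-(propan-2-yl)-6-oxabicyclo[3.2.0]heptan-7-one | C=C[C@@]1(C)CC[C@]2(C(C)C)OC(=O)[C@H]12 | intermediate
11 | (1R,2S,5R)-2-methyl-5-(propan-2-yl)-2-(1,2,4-trioxolan-3-yl)-6-oxabicyclo[3.2.0]heptan-7-one (epimers at the trioxolane carbon; not isolated) | C1(OCOO1)[C@@]2(C)CC[C@]3(C(C)C)OC(=O)[C@H]23 | intermediate
12 | (1R,2S,5R)-2-methyl-7-oxo-5-(propan-2-yl)-6-oxabicyclo[3.2.0]heptane-2-carbaldehyde | O=C[C@@]1(C)CC[C@]2(C(C)C)OC(=O)[C@H]12 | intermediate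
13 | (1R,2S,5R)-2-[(1R)-1-hydroxyprop-2-en-1-yl]-2-methyl-5-(propan-2-yl)-6-oxabicyclo[3.2.0]heptan-7-one | C=C[C@@H](O)[C@@]1(C)CC[C@]2(C(C)C)OC(=O)[C@H]12 | intermediate
14 | (1R,2S,5R)-2-methyl-5-(propan-2-yl)-2-{(1R)-1-[(triethylsilyl)oxy]prop-2-en-1-yl}-6-oxabicyclo[3.2.0]heptan-7-one | C=C[C@@H](O[Si](CC)(CC)CC)[C@@]1(C)CC[C@]2(C(C)C)OC(=O)[C@H]12 | intermediate
15 | (1R,2S,3S)-2-(hydroxymethyl)-3-methyl-1-(propan-2-yl)-3-{(1R)-1-[(triethylsilyl)oxy]prop-2-en-1-yl}cyclopentan-1-ol | C=C[C@@H](O[Si](CC)(CC)CC)[C@@]1(C)CC[C@@](O)(C(C)C)[C@@H]1CO | intermediate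
16 | (1R,2S,5R)-5-hydroxy-2-methyl-5-(propan-2-yl)-2-{(1R)-1-[(triethylsilyl)oxy]prop-2-en-1-yl}cyclopentane-1-carbaldehyde | C=C[C@@H](O[Si](CC)(CC)CC)[C@@]1(C)CC[C@@](O)(C(C)C)[C@@H]1C=O | intermediate
17 | (1R,2S,3S)-2-[(1S)-1-hydroxy-3-methylbut-3-en-1-yl]-3-methyl-1-(propan-2-yl)-3-{(1R)-1-[(triethylsilyl)oxy]prop-2-en-1-yl}cyclopentan-1-ol | C=C[C@@H](O[Si](CC)(CC)CC)[C@@]1(C)CC[C@@](O)(C(C)C)[C@@H]1[C@@H](O)CC(C)=C | intermediate
18 | 4-[(tert-butyldimethylsilyl)oxy]benzoic acid | CC(C)(C)[Si](C)(C)Oc1ccc(cc1)C(=O)O | starting material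
19 | O-acylisourea from 18 and DCC (not isolated) | CC(C)(C)[Si](C)(C)Oc1ccc(cc1)C(=O)OC(=NC1CCCCC1)NC1CCCCC1 | intermediate
20 | (1S)-1-[(1S,2R,5S)-2-hydroxy-5-methyl-2-(propan-2-yl)-5-{(1R)-1-[(triethylsilyl)oxy]prop-2-en-1-yl}cyclopentyl]-3-methylbut-3-en-1-yl 4-[(tert-butyldimethylsilyl)oxy]benzoate | C=C[C@@H](O[Si](CC)(CC)CC)[C@@]1(C)CC[C@@](O)(C(C)C)[C@@H]1[C@@H](OC(=O)c2ccc(O[Si](C)(C)C(C)(C)C)cc2)CC(C)=C | intermediate
21 | (3R,3aS,4S,8R,8aS)-3-hydroxy-6,8a-dimethyl-3-(propan-2-yl)-8-[(triethylsilyl)oxy]-1,2,3,3a,4,5,8,8a-octahydroazulen-4-yl 4-[(tert-butyldimethylsilyl)oxy]benzoate | CC[Si](CC)(CC)O[C@@H]1C=C(C)C[C@H](OC(=O)c2ccc(O[Si](C)(C)C(C)(C)C)cc2)[C@@H]2[C@]1(C)CC[C@@]2(O)C(C)C | intermediate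
22 | (3R,3aS,4S,8R,8aS)-3,8-dihydroxy-6,8a-dimethyl-3-(propan-2-yl)-1,2,3,3a,4,5,8,8a-octahydroazulen-4-yl 4-[(tert-butyldimethylsilyl)oxy]benzoate | O[C@@H]1C=C(C)C[C@H](OC(=O)c2ccc(O[Si](C)(C)C(C)(C)C)cc2)[C@@H]2[C@]1(C)CC[C@@]2(O)C(C)C | intermediate
23 | angelic acid, (2Z)-2-methylbut-2-enoic acid | C/C=C(/C)C(=O)O | starting material
24 | (2Z)-2-methylbut-2-enoic 2,4,6-trichlorobenzoic anhydride (not isolated) | C/C=C(/C)C(=O)OC(=O)c1c(Cl)cc(Cl)cc1Cl | intermediate
25 | (3R,3aS,4S,8R,8aS)-3-hydroxy-6,8a-dimethyl-8-{[(2Z)-2-methylbut-2-enoyl]oxy}-3-(propan-2-yl)-1,2,3,3a,4,5,8,8a-octahydroazulen-4-yl 4-[(tert-butyldimethylsilyl)oxy]benzoate | C/C=C(/C)C(=O)O[C@@H]1C=C(C)C[C@H](OC(=O)c2ccc(O[Si](C)(C)C(C)(C)C)cc2)[C@@H]2[C@]1(C)CC[C@@]2(O)C(C)C | intermediate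
26 | (3R,3aS,4S,8R,8aS)-3-hydroxy-6,8a-dimethyl-8-{[(2Z)-2-methylbut-2-enoyl]oxy}-3-(propan-2-yl)-1,2,3,3a,4,5,8,8a-octahydroazulen-4-yl 4-hydroxybenzoate | C/C=C(/C)C(=O)O[C@@H]1C=C(C)C[C@H](OC(=O)c2ccc(O)cc2)[C@@H]2[C@]1(C)CC[C@@]2(O)C(C)C | target

**Count and risks**

Total step count: 16. Longest linear sequence: 16 steps (1 to 26); 18 and 23 are commercial.

Steps most likely to fail:

Step 5 (proposed new method). The ketene may be consumed by intermolecular reaction (dimerisation, adventitious water) before the strained four-membered closure, or O–H insertion of the carbene may compete with the shift. Fallback with known chemistry, from 8 back to 10: irradiation of 8 in aqueous THF (Wolff rearrangement with capture by water) should give the cis β-hydroxy acid (1R,2R,5R)-2-ethenyl-5-hydroxy-2-methyl-5-(propan-2-yl)cyclopentane-1-carboxylic acid F1 together with its carboxyl-carbon epimer F2. Treatment of F1 with PhSO2Cl in pyridine activates the acid as its mixed benzenesulfonic anhydride F3, which the cis hydroxyl should close to lactone 10. F2 cannot lactonise and is separated.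

Step 1. The oxidation may lack site selectivity, with attack at the other ring CH2 or at the methyl group giving isomeric enones. Fallback from 1 to 3: hydroxyl-directed epoxidation (VO(acac)2, t-BuOOH) should give the cis-epoxy alcohol (1R,2S,4S)-1,2-epoxy-p-menthan-4-ol F4. Silylation (Et3SiOTf, 2,6-lutidine) gives its triethylsilyl ether F5. PhSeNa in EtOH opens the epoxide at the secondary carbon to the hydroxy selenide F6. H2O2 gives the selenoxide F7, which can only eliminate away from the carbinol carbon and should give the tertiary allylic alcohol F8. Oxidative 1,3-transposition with pyridinium chlorochromate, C5H5NH[CrO3Cl], then delivers enone 3.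

Step 7. Catalyst control may fail to override the intrinsic facial bias of the hindered aldehyde, or the addition may be too slow, giving poor facial selectivity at C10. Fallback from 12 to 13: addition of CH2=CHMgBr should give 13 together with its carbinol epimer F9. Dess–Martin oxidation of the mixture gives the vinyl ketone F10. Corey–Bakshi–Shibata reduction with the (S)-2-methyl-oxazaborolidine and catecholborane (quaternary carbon as the large group) should then return 13 as the (R)-carbinol.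

**Further compounds**

F1 | step 5 | (1R,2R,5R)-2-ethenyl-5-hydroxy-2-methyl-5-(propan-2-yl)cyclopentane-1-carboxylic acid | C=C[C@@]1(C)CC[C@@](O)(C(C)C)[C@@H]1C(=O)O
F2 | step 5 | (1S,2R,5R)-2-ethenyl-5-hydroxy-2-methyl-5-(propan-2-yl)cyclopentane-1-carboxylic acid | C=C[C@@]1(C)CC[C@@](O)(C(C)C)[C@H]1C(=O)O
F3 | step 5 | benzenesulfonic (1R,2R,5R)-2-ethenyl-5-hydroxy-2-methyl-5-(propan-2-yl)cyclopentane-1-carboxylic anhydride | C=C[C@@]1(C)CC[C@@](O)(C(C)C)[C@@H]1C(=O)OS(=O)(=O)c1ccccc1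
F4 | step 1 | (1R,2S,4S)-1,2-epoxy-p-menthan-4-ol (epoxide cis to hydroxyl) | C[C@@]12CC[C@@](O)(C(C)C)C[C@@H]1O2
F5 | step 1 | triethylsilyl ether of (1R,2S,4S)-1,2-epoxy-p-menthan-4-ol | C[C@@]12CC[C@@](O[Si](CC)(CC)CC)(C(C)C)C[C@@H]1O2
F6 | step 1 | (1R,2R,4S)-1-methyl-2-(phenylselanyl)-4-(propan-2-yl)-4-[(triethylsilyl)oxy]cyclohexan-1-ol | C[C@@]1(O)CC[C@@](O[Si](CC)(CC)CC)(C(C)C)C[C@H]1[Se]c1ccccc1
F7 | step 1 | (1R,2R,4S)-1-methyl-2-(phenylseleninyl)-4-(propan-2-yl)-4-[(triethylsilyl)oxy]cyclohexan-1-ol (selenoxide) | C[C@@]1(O)CC[C@@](O[Si](CC)(CC)CC)(C(C)C)C[C@H]1[Se](=O)c1ccccc1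
F8 | step 1 | (1R,4R)-1-methyl-4-(propan-2-yl)-4-[(triethylsilyl)oxy]cyclohex-2-en-1-ol | C[C@@]1(O)CC[C@@](O[Si](CC)(CC)CC)(C(C)C)C=C1
F9 | step 7 | (1R,2S,5R)-2-[(1S)-1-hydroxyprop-2-en-1-yl]-2-methyl-5-(propan-2-yl)-6-oxabicyclo[3.2.0]heptan-7-one | C=C[C@H](O)[C@@]1(C)CC[C@]2(C(C)C)OC(=O)[C@H]12
F10 | step 7 | (1R,2S,5R)-2-methyl-5-(propan-2-yl)-2-(prop-2-enoyl)-6-oxabicyclo[3.2.0]heptan-7-one | C=CC(=O)[C@@]1(C)CC[C@]2(C(C)C)OC(=O)[C@H]12
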